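**Plan**

1. Numbering follows labdane: decalin C1–C10, chain C11–C16 on C9, C17 on C8, C18/C19 on C4, C20 on C10; α is the face opposite C20; "hexanorlabdane" is the C14 decalin core without C11–C16. The retrosynthesis cuts, in order: the ester C–O at O-6 and the C7 carbinol (back to a 7-ketone); C14=C15 and C12=C13 of the chain; C8–O; C9–C11 (with the C7 oxygen traced back to C9); and last C1–C10 together with C4–C5.
2. Enabling feature: in ring B, C6 and C9 are para and can both be carbonyls, C8 and C10 carry methyls, and the C5–C10 bond lies between them. Ring B is therefore a latent 2,6-dimethyl-1,4-benzoquinone whose C5=C10 bond is a doubly activated dienophile, and C1–C4 with the gem-dimethyl C4 is 4-methylpenta-1,3-diene.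
3. Forward: ring B is bought as the quinone; ring A is annulated onto its C5=C10 edge (step 1); ring B is adjusted (steps 2–11); the chain grows from a C9 allyl group (steps 6, 12, 13); esterification and one reduction finish the route.
4. Stereochemistry: C10 from the chiral boron catalyst; C5 by equilibration next to the C6 ketone; C9 by axial protonation in the dissolving-metal reduction; C8 by α-face oxidation of the Δ7 enol ether; C6 by equilibration next to the C7 ketone; C7 by axial hydride delivery; 12E from cross-metathesis; the Z ester from angelic acid.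

Key step: step 1

Assumption: the (R)-configured oxazaborolidinium cation is taken to leave open the face of the reacting C=C that is Si at the methyl-bearing carbon (future C10) and Re at the CH carbon (future C5), giving the (4aR,8aS) adduct; if its preference is the opposite, the (S)-configured catalyst is used with nothing else changed.

**Route**

Step 1
Reactants: 1 2,6-dimethyl-1,4-benzoquinone; 2 4-methylpenta-1,3-diene
Product: 3 (4aR,8aS)-2,5,5,8a-tetramethyl-4a,5,8,8a-tetrahydronaphthalene-1,4-dione (cis-fused adduct; 5β-H, 10β-CH3)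
Conditions: oxazaborolidinium triflimide (20 mol%) from (R)-3,3-diphenyl-1-(2-methylphenyl)tetrahydro-1H,3H-pyrrolo[1,2-c][1,3,2]oxazaborole and HNTf2, 2 (4 equiv), CH2Cl2, −78 → −40 °C
Reagents that add atoms: none
Why: The boron cation binds the quinone carbonyl flanked by two CH groups (the more basic and less hindered oxygen, the future C6 carbonyl) and lowers the LUMO of the adjacent C=C, so that a normal-demand, strongly asynchronous [4+2] cycloaddition joins the unsubstituted diene terminus to the methyl-bearing β-carbon (C1–C10) and the dimethyl-substituted terminus to the α-carbon (C4–C5). The closest known reaction type is the oxazaborolidinium-catalysed enantioselective Diels–Alder reaction of alkyl-1,4-benzoquinones with acyclic 1,3-dienes. Ring A is the only ring closed, by intermolecular [4+2] annulation onto the C5=C10 edge of ring B, suprafacial on both partners. The quaternary C10 is set by the catalyst, whose aryl group covers one face of the bound quinone; C5 follows as cis (5β-H) from the suprafacial addition and is corrected in step 3. The step needs regioselectivity, secured by the match of the largest diene HOMO coefficient (C1) with the largest LUMO coefficient of the activated enone (its β-carbon) and by the avoidance of vicinal quaternary carbons. It also needs mono-addition, secured because the two C=C bonds of 1 are homotopic and the enedione C=C left in 3 is a far poorer dienophile than the quinone.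

Step 2
Reactants: 3 cis-fused adduct
Product: 4 (4aR,8aS)-2,5,5,8a-tetramethyl-4a,5,6,7,8,8a-hexahydronaphthalene-1,4-dione (cis-fused; 5β-H)
Conditions: H2 (1 atm), RhCl(PPh3)3 (5 mol%), benzene/EtOH, rt
Reagents that add atoms: none
Why: Homogeneous hydrogenation with RhCl(PPh3)3 is governed by alkene substitution, so the cis-disubstituted ring A alkene should be saturated while the trisubstituted, electron-poor enedione C=C and both carbonyls stay; no stereocentre is formed.

Step 3
Reactants: 4 cis-fused enedione
Product: 5 (4aS,8aS)-2,5,5,8a-tetramethyl-4a,5,6,7,8,8a-hexahydronaphthalene-1,4-dione (trans-fused; hexanorlabd-7-ene-6,9-dione, 5α-H)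
Conditions: DBU (0.5 equiv), toluene, 60 °C, to constant isomer ratio
Reagents that add atoms: none
Why: Base-mediated epimerisation through the C5–C6 enolate, C5–H being the only enolisable position (C10 is quaternary, C7 and C8 are sp2); with ring A a saturated chair the trans-fused decalin (5α-H) is expected to be the thermodynamic isomer, as in natural 6-oxo-7-ene terpenoids of this skeleton, and C10 cannot change.

Step 4
Reactants: 5 trans-fused enedione
Product: 6 6β-hydroxy-hexanorlabd-7-en-9-one
Conditions: NaBH4 (1.0 equiv), CeCl3·7H2O, MeOH/CH2Cl2, −78 °C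
Reagents that add atoms: none
Why: Luche 1,2-reduction: the C6 carbonyl (flanked by a CH and a vinylic CH) is far more accessible than the C9 carbonyl between quaternary C10 and methyl-bearing C8, and hydride enters from the α-face, away from the syn-axial C19 and C20 methyls, to set the 6β-alcohol (inverted in step 10).

Step 5
Reactants: 6 6β-hydroxy enone
Product: 7 6β-(methoxymethoxy)-hexanorlabd-7-en-9-one
Conditions: MOMCl (3 equiv), i-Pr2NEt, n-Bu4NI (cat.), CH2Cl2, 0 → 40 °C
Reagents that add atoms: chloromethyl methyl ether, COCCl
Why: O-alkylation with the small, highly electrophilic MOMCl protects the hindered axial alcohol as an acetal that survives the Grignard, chromium, dissolving-metal and base steps and cannot migrate; no stereocentre is touched.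

Step 6
Reactants: 7 6β-MOM enone
Product: 8 9α-allyl-9β-hydroxy-6β-(methoxymethoxy)-hexanorlabd-7-ene
Conditions: CH2=CHCH2MgBr (2 equiv), THF, −78 °C; aq NH4Cl
Reagents that add atoms: allylmagnesium bromide, C=CC[Mg]Br
Why: Grignard 1,2-addition: the allyl reagent adds through a six-membered transition state even to hindered enone carbonyls, here at C9 (the only carbonyl) from the α-face anti to C20; the new C9 stereocentre is of no consequence because it is erased in step 7.

Step 7
Reactants: 8 tertiary allylic alcohol
Product: 9 9-allyl-6β-(methoxymethoxy)-hexanorlabd-8-en-7-one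
Conditions: pyridinium chlorochromate C5H5NH[CrO3Cl] (3 equiv), NaOAc, 4 Å molecular sieves, CH2Cl2, rt
Reagents that add atoms: pyridinium chlorochromate, [O-][Cr](=O)(=O)Cl.c1cc[nH+]cc1
Why: Babler–Dauben oxidative 1,3-transposition: the chromate ester at O-9 undergoes a [3,3]-shift to C7 and the resulting secondary allylic chromate is oxidised to the 7-oxo-Δ8 enone, which moves the oxygen function from C9 to C7 (the new oxygen comes from chromium) and leaves the allyl group on sp2 C9.

Step 8
Reactants: 9 tetrasubstituted enone
Product: 11 9β-allyl-6β-(methoxymethoxy)-7-(triethylsilyloxy)-hexanorlabd-7-ene, via lithium enolate 10 (not isolated)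
Conditions: Li (2.5 equiv), t-BuOH (1.0 equiv), NH3(l)/THF, −78 °C; NH3 evaporated; Et3SiCl (3 equiv), Et3N, THF, −78 → 0 °C
Reagents that add atoms: chlorotriethylsilane, CC[Si](CC)(CC)Cl
Why: Birch-type conjugate reduction of the tetrasubstituted enone: the β-carbon C9 is protonated axially from the α-face so that the allyl group becomes equatorial (9α-H set here), and the Δ7 enolate forms regiospecifically and is trapped on oxygen; the isolated terminal alkene and the acetal are not reduced.

Step 9
Reactants: 11 triethylsilyl enol ether
Product: 12 9β-allyl-6β-(methoxymethoxy)-8α-(triethylsilyloxy)-hexanorlabdan-7-one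
Conditions: mCPBA (1.1 equiv), NaHCO3, CH2Cl2, −20 → 0 °C
Reagents that add atoms: meta-chloroperoxybenzoic acid, OOC(=O)c1cccc(Cl)c1
Why: Rubottom oxidation: the peracid attacks the electron-rich tetrasubstituted enol ether (not the monosubstituted alkene) from the α-face, opposite the axial C20 methyl and the axial 6β-acetal oxygen, and 1,4-silyl migration gives the 8α-silyloxy 7-ketone with C17 axial (C8 set here).

Step 10
Reactants: 12 6β-MOM ketone
Product: 13 9β-allyl-6α-(methoxymethoxy)-8α-(triethylsilyloxy)-hexanorlabdan-7-one
Conditions: DBU (1 equiv), toluene, 80 °C, to constant isomer ratio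
Reagents that add atoms: none
Why: Thermodynamic epimerisation through the C6–C7 enolate, the only one possible since C8 is quaternary: the 6β-oxygen is syn-axial to the C19 and C20 methyls, so equilibration should end at the equatorial 6α-epimer, while C8 and C9 cannot epimerise.

Step 11
Reactants: 13 6α-MOM ketone
Product: 14 9β-allyl-6α,8α-dihydroxy-hexanorlabdan-7-one
Conditions: HCl (3 M in MeOH), rt → 40 °C
Reagents that add atoms: none
Why: Acid-catalysed acetal exchange and silyl ether methanolysis free the 6α- and 8α-hydroxy groups at a stage where no acid-sensitive diene is present; the ketone, the monosubstituted alkene and all stereocentres should be stable.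

Step 12
Reactants: 14 allyl diol ketone
Product: 15 (12E)-6α,8α-dihydroxy-7-oxo-15-norlabd-12-en-14-al
Conditions: methacrolein (10 equiv), second-generation Hoveyda–Grubbs catalyst RuCl2(H2IMes)(=CH-C6H4-2-Oi-Pr) (5 mol%), CH2Cl2, 40 °C
Reagents that add atoms: methacrolein, C=C(C)C=O
Why: Olefin cross-metathesis of the monosubstituted alkene with excess methacrolein, a 1,1-disubstituted electron-poor partner that does not homodimerise, should give the trisubstituted enal as the thermodynamically favoured 12E isomer; free hydroxy and keto groups are tolerated.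

Step 13
Reactants: 15 enal
Product: 16 6α,8α-dihydroxylabda-12E,14-dien-7-one
Conditions: Ph3PCH3Br (3 equiv), KN(SiMe3)2 (2.8 equiv), THF, 0 °C; then 15, −78 → 0 °C
Reagents that add atoms: methyltriphenylphosphonium bromide, C[P+](c1ccccc1)(c1ccccc1)c1ccccc1.[Br-]
Why: Wittig methylenation is far faster at the unhindered conjugated aldehyde than at the C7 ketone, which is flanked by a quaternary and an oxygenated carbon, and forms C14=C15 with the 12E geometry kept; the ylide is too weak a base to ionise the hydroxy groups to a harmful extent.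

Step 14
Reactants: 16 diene diol ketone
Product: 17 6α-angeloyloxy-8α-hydroxylabda-12E,14-dien-7-one
Conditions: angelic acid (3 equiv), 2,4,6-trichlorobenzoyl chloride (3 equiv), Et3N, toluene, rt; then 16, 80 °C
Reagents that add atoms: angelic acid, C/C=C(/C)C(=O)O
Why: Yamaguchi-type mixed-anhydride esterification without a nucleophilic amine catalyst acylates the secondary 6α-hydroxy group (the tertiary 8α-hydroxy group is inert) and avoids the addition–elimination pathway that turns angelates into tiglates, so the Z geometry is kept.

Step 15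
Reactants: 17 angeloyloxy ketone
Product: 18 6α-angeloyloxylabda-12E,14-diene-7β,8α-diol (target)
Conditions: NaBH4 (1.5 equiv), CeCl3·7H2O, MeOH, −78 °C; AcOH quench at −78 °C
Reagents that add atoms: none
Why: Luche reduction: hydride adds to the C7 ketone along the axial α-trajectory, opposite the axial C17 methyl on C8, to give the equatorial 7β-alcohol (C7 set here); the low temperature and acidic quench suppress 6→7 acyl migration, and NaBH4 leaves the ester, the diene and the enoate C=C alone.

**Compound list**

1 | 2,6-dimethyl-1,4-benzoquinone | CC1=CC(=O)C=C(C)C1=O | starting material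
2 | 4-methylpenta-1,3-diene | C=CC=C(C)C | starting material
3 | (4aR,8aS)-2,5,5,8a-tetramethyl-4a,5,8,8a-tetrahydronaphthalene-1,4-dione (cis-fused) | O=C1C(C)=CC(=O)[C@@H]2C(C)(C)C=CC[C@@]21C | intermediate
4 | (4aR,8aS)-2,5,5,8a-tetramethyl-4a,5,6,7,8,8a-hexahydronaphthalene-1,4-dione (cis-fused) | O=C1C(C)=CC(=O)[C@@H]2C(C)(C)CCC[C@@]21C | intermediate
5 | (4aS,8aS)-2,5,5,8a-tetramethyl-4a,5,6,7,8,8a-hexahydronaphthalene-1,4-dione (trans-fused) | O=C1C(C)=CC(=O)[C@H]2C(C)(C)CCC[C@@]21C | intermediate
6 | 6β-hydroxy-hexanorlabd-7-en-9-one | O=C1C(C)=C[C@@H](O)[C@H]2C(C)(C)CCC[C@@]21C | intermediate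
7 | 6β-(methoxymethoxy)-hexanorlabd-7-en-9-one | O=C1C(C)=C[C@@H](OCOC)[C@H]2C(C)(C)CCC[C@@]21C | intermediate
8 | 9α-allyl-9β-hydroxy-6β-(methoxymethoxy)-hexanorlabd-7-ene | C=CC[C@]1(O)C(C)=C[C@@H](OCOC)[C@H]2C(C)(C)CCC[C@@]21C | intermediate
9 | 9-allyl-6β-(methoxymethoxy)-hexanorlabd-8-en-7-one | C=CCC1=C(C)C(=O)[C@@H](OCOC)[C@H]2C(C)(C)CCC[C@@]21C | intermediate
10 | lithium 9β-allyl-6β-(methoxymethoxy)-hexanorlabd-7-en-7-olate (not isolated) | C=CC[C@H]1C(C)=C([O-])[C@@H](OCOC)[C@H]2C(C)(C)CCC[C@@]21C.[Li+] | intermediate
11 | 9β-allyl-6β-(methoxymethoxy)-7-(triethylsilyloxy)-hexanorlabd-7-ene | C=CC[C@H]1C(C)=C(O[Si](CC)(CC)CC)[C@@H](OCOC)[C@H]2C(C)(C)CCC[C@@]21C | intermediate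
12 | 9β-allyl-6β-(methoxymethoxy)-8α-(triethylsilyloxy)-hexanorlabdan-7-one | C=CC[C@H]1[C@](C)(O[Si](CC)(CC)CC)C(=O)[C@@H](OCOC)[C@H]2C(C)(C)CCC[C@@]21C | intermediate
13 | 9β-allyl-6α-(methoxymethoxy)-8α-(triethylsilyloxy)-hexanorlabdan-7-one | C=CC[C@H]1[C@](C)(O[Si](CC)(CC)CC)C(=O)[C@H](OCOC)[C@H]2C(C)(C)CCC[C@@]21C | intermediate
14 | 9β-allyl-6α,8α-dihydroxy-hexanorlabdan-7-one | C=CC[C@H]1[C@](C)(O)C(=O)[C@H](O)[C@H]2C(C)(C)CCC[C@@]21C | intermediate
15 | (12E)-6α,8α-dihydroxy-7-oxo-15-norlabd-12-en-14-al | O=C/C(C)=C/C[C@H]1[C@](C)(O)C(=O)[C@H](O)[C@H]2C(C)(C)CCC[C@@]21C | intermediate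
16 | 6α,8α-dihydroxylabda-12E,14-dien-7-one | C=C/C(C)=C/C[C@H]1[C@](C)(O)C(=O)[C@H](O)[C@H]2C(C)(C)CCC[C@@]21C | intermediate
17 | 6α-angeloyloxy-8α-hydroxylabda-12E,14-dien-7-one | C=C/C(C)=C/C[C@H]1[C@](C)(O)C(=O)[C@H](OC(=O)/C(C)=C\C)[C@H]2C(C)(C)CCC[C@@]21C | intermediate
18 | 6α-angeloyloxylabda-12E,14-diene-7β,8α-diol | C=C/C(C)=C/C[C@H]1[C@](C)(O)[C@@H](O)[C@H](OC(=O)/C(C)=C\C)[C@H]2C(C)(C)CCC[C@@]21C | target

**Summary**

Total steps: 15. Longest linear sequence: 15 steps (the route is fully linear from 1 and 2).

Steps most likely to fail: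

Step 1. The diene carries a methyl group cis to the chain at C4, which disfavours the s-cis conformation. The cycloaddition may therefore be slow compared with cationic oligomerisation of the diene, or may run through a loose, poorly face-selective transition state. Fallback: from 1 and 2 the cycloaddition is run without chiral control (SnCl4, CH2Cl2, −78 °C, or neat at 12 kbar), which should give 3 together with its mirror image (4aS,8aR)-2,5,5,8a-tetramethyl-4a,5,8,8a-tetrahydronaphthalene-1,4-dione F1. The enantiomers are separated by preparative chromatography on a chiral stationary phase, and the route is rejoined at 3.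

Step 3. With four sp2 carbons in ring B the cis and trans ring fusions may lie close in energy, so the equilibration may stop at a mixture. Fallback: from 4 the enedione C=C is reduced with Zn dust in AcOH to the cis-fused saturated dione F2. This is equilibrated at C5 and C8 with NaOMe in MeOH to the trans-fused saturated dione F3, in which ring B is a chair whose axial hydrogens disfavour the cis fusion. Dehydrogenation with IBX in DMSO at 65 °C, possible only across C7–C8, returns the route to 5, which is reduced in step 4 before it meets base again.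

Step 8. The axial 6β C–O bond is aligned with the π system of the enone radical anion and may be cleaved reductively before C9 is protonated. Fallback: from 9 the acetal is removed first (HCl, MeOH, 40 °C) to give 9-allyl-6β-hydroxy-hexanorlabd-8-en-7-one F4. In Li/NH3 its hydroxy group is present as the lithium alkoxide, which cannot leave, and the same reduction gives the dilithium alkoxide enolate F5. Excess Et3SiCl/Et3N silylates both oxygens to 9β-allyl-6β,7-bis(triethylsilyloxy)-hexanorlabd-7-ene F6. The conditions of step 9 then give the 6β,8α-bis(triethylsilyloxy) ketone F7, those of step 10 its 6α-epimer F8, and the acidic methanolysis of step 11 removes both silyl groups and returns the route to 14.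

**Further compounds**

F1 | step 1 | (4aS,8aR)-2,5,5,8a-tetramethyl-4a,5,8,8a-tetrahydronaphthalene-1,4-dione | O=C1C(C)=CC(=O)[C@H]2C(C)(C)C=CC[C@]21C
F2 | step 3 | cis-fused hexanor-5β,8βH-labdane-6,9-dione | O=C1[C@H](C)CC(=O)[C@@H]2C(C)(C)CCC[C@@]21C
F3 | step 3 | trans-fused hexanor-8βH-labdane-6,9-dione | O=C1[C@H](C)CC(=O)[C@H]2C(C)(C)CCC[C@@]21C
F4 | step 8 | 9-allyl-6β-hydroxy-hexanorlabd-8-en-7-one | C=CCC1=C(C)C(=O)[C@@H](O)[C@H]2C(C)(C)CCC[C@@]21C
F5 | step 8 | dilithium 9β-allyl-hexanorlabd-7-ene-6β,7-diolate | C=CC[C@H]1C(C)=C([O-])[C@@H]([O-])[C@H]2C(C)(C)CCC[C@@]21C.[Li+].[Li+]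
F6 | step 8 | 9β-allyl-6β,7-bis(triethylsilyloxy)-hexanorlabd-7-ene | C=CC[C@H]1C(C)=C(O[Si](CC)(CC)CC)[C@@H](O[Si](CC)(CC)CC)[C@H]2C(C)(C)CCC[C@@]21C
F7 | step 8 | 9β-allyl-6β,8α-bis(triethylsilyloxy)-hexanorlabdan-7-one | C=CC[C@H]1[C@](C)(O[Si](CC)(CC)CC)C(=O)[C@@H](O[Si](CC)(CC)CC)[C@H]2C(C)(C)CCC[C@@]21C
F8 | step 8 | 9β-allyl-6α,8α-bis(triethylsilyloxy)-hexanorlabdan-7-one | C=CC[C@H]1[C@](C)(O[Si](CC)(CC)CC)C(=O)[C@H](O[Si](CC)(CC)CC)[C@H]2C(C)(C)CCC[C@@]21C
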